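The runs were computed on assumed constants; scatter was added.

Both flasks hold the same amounts of starting material and precatalyst, but gamma gets less partner, fed in, and twice the time of delta.

| flask | starting material | partner | precatalyst | temperature | remark | time |
|---|---|---|---|---|---|---|
| ash | 0.20 M | 0.15 M (fed, over 25 s) | 4 mM | 35 °C | run made earlier |  |
| elm | 0.20 M | 0.31 M (fed, over 25 s) | 4 mM | 46 °C | run made earlier |  |
| gamma | 0.20 M | 0.240 M (fed, over 25 s) | 4.0 mM | 40 °C |  | 6.0 min |
| delta | 0.20 M | 0.400 M | 4.0 mM | 40 °C | everything together at the start | 3.0 min |

| run | time / min | product / % |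
|---|---|---|
| ash | 0.500 | 0 |
| ash | 1.50 | 0 |
| ash | 3.00 | 1.9 |
| ash | 4.00 | 3.8 |
| ash | 6.00 | 6.5 |
| elm | 0.500 | 1.4 |
| elm | 1.50 | 2.4 |
| elm | 3.00 | 15.1 |
| elm | 4.00 | 24.4 |
| elm | 6.00 | 45.8 |

(standard deviation of a reading: 1 percentage point)



- the flask that ends with the higher amount of product, in percent of the starting material charged, or "neither" when 2 percentage points or less lies between them (gamma / delta / neither)
- final product, as a percentage of the starting material charged, in gamma
- final product, as a percentage of the starting material charged, in delta

In ash and elm the product stays near zero, then climbs roughly along a line. I draw that line through the readings at 3.00 min and 6.00 min. Its slope r, as a fraction of the charge per minute, reads 0.0153 min⁻¹ in ash and 0.102 min⁻¹ in elm. Run back to zero, it gives a lag of 1.76 min in ash and 1.52 min in elm. I take the mean as the lag L, 1.64 min, and treat it as a correction to the clock: product is r(t − L). I assume the same L for delta, though that is a guess. L takes a quarter of gamma's time but half of delta's.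

So I define the catch-up factor F, the ratio of gamma's working time to delta's, and the rate ratio delta needs to draw level, here 3.21. Both flasks stand at 40 °C, near the middle of ash and elm, so, assuming first order in partner, I take the rate per mole of partner as the geometric mean of those two runs, 0.184 L mol⁻¹ min⁻¹. Gamma then runs at 0.0441 min⁻¹ and makes 19.2%. Delta runs at 0.0735 min⁻¹ and makes 9.97%.

The weak link is that order: ash and elm changed partner and temperature together. So I reforge it: delta has 1.67 times gamma's partner, and even a rate following its square gains 2.78, which is less than F. I commit to gamma.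

The forecast also says gamma, with 17% and 10%, its gamma below mine, and adds “delta's lag and order remain uncertain”. Gamma gives 20.1% and delta 10.3%.

    partner + free catalyst → catalyst intermediate A (k = 490 L mol⁻¹ min⁻¹, Ea = 56.0 kJ mol⁻¹)
    starting material + catalyst intermediate A → catalyst intermediate B (k = 120 L mol⁻¹ min⁻¹, Ea = 54.0 kJ mol⁻¹)
    starting material + free catalyst → spent catalyst (k = 2.50 L mol⁻¹ min⁻¹, Ea = 44.0 kJ mol⁻¹)
    catalyst intermediate B → free catalyst + product (k = 15.0 min⁻¹, Ea = 69.0 kJ mol⁻¹)
    partner + precatalyst → free catalyst + spent reagent (k = 0.410 L mol⁻¹ min⁻¹, Ea = 48.0 kJ mol⁻¹)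
    (constants at 40 °C)

Neither flask has come to rest: 79% of the starting material stands in gamma and 89% in delta. Over its working time delta ran at 0.0760 min⁻¹ and gamma at 0.0461 min⁻¹, a ratio of 1.65, less than F. Delta's line predicts 78.7% at 12 min, and that flask stores 77.4%. Longer still, gamma reaches 99.7% at 60.0 min. At 30.0 min delta holds 99.8% product, with 0.0282% of its starting material, the limiting reagent, and 48.3% of its partner.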